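(The earlier runs and the new flask stem from a simulated flask with constants of no real substance.)

How much other capture product stands against target in the delta flask at the early and the late time, and does the next charge of this recipe need a sample before its first reading?

| flask | substrate | first nucleophile | second nucleophile | remark | time |
|---|---|---|---|---|---|
| delta | 20 mM | 30 mM | 22 mM | the very flask that is asked about, followed so far |  |
| zeta | 20 mM | 30 mM | 33 mM | run made earlier |  |
| flask | 20 mM | 30.0 mM | 22.0 mM |  | 2.0 min |

| run | time / s | other capture product / % | target / % |
|---|---|---|---|
| delta | 10.0 | 46.2 | 3.5 |
| delta | 20.0 | 48.9 | 3.8 |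
| delta | 50.0 | 50.4 | 3.9 |
| zeta | 10.0 | 55.3 | 3.4 |
| zeta | 15.0 | 58.8 | 2.9 |
| zeta | 30.0 | 60.8 | 3.5 |
| zeta | 50.0 | 60.1 | 1.7 |

(readings scatter by 0.5 percentage points)

- share of other capture product in other capture product plus target at 0.25 s
- share of other capture product in other capture product plus target at 2.0 min
- which of other capture product and target there is more of at 2.0 min

We reckon with S, the apparent selectivity factor: the ratio of other capture product to target at the last reading, multiplied by the charge of first nucleophile over the charge of second nucleophile. Delta at 50.0 s gives 17.6, a reading with a scatter of 0.5 percentage points on a target of 3.9%. Zeta, pooled from 15.0 s on, gives 20.2, so we take the ratio of other capture product to target as following the charge of second nucleophile between these two runs. Zeta's other capture product goes from 60.8% to 60.1% between 30.0 s and 50.0 s, so we carry S to 2.0 min: delta's share is 92.8%, with other capture product ahead.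

But S is a ratio of amounts gathered over a run, and delta's earliest reading stands at 10.0 s. We commit to no figure for 0.25 s and decide to keep the charges and add an early sample.

The forecast gave 94%, 93% and other capture product ahead, on the ground: “Nothing shows conversion of one product into the other”.

The delta flask gives 79.4% at 0.25 s, 93.1% at 2.0 min, and other capture product ahead, 49.1% against 3.64% of target. In this flask at 0.200 min first nucleophile stands at 2.85% of its charge, and the passing of first nucleophile into homo dimer has 97% of its turnover up to the asked time behind it. Put in the terms of S, the amounts formed in this flask up to 0.25 s give 5.27, beside the 17.6 read from delta at 50.0 s.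

    second nucleophile + intermediate → other capture product (k = 190 L mol⁻¹ s⁻¹)
    2 first nucleophile → homo dimer (k = 45.0 L mol⁻¹ s⁻¹)
    intermediate → side product (k = 2.40 s⁻¹)
    substrate → intermediate (k = 0.260 s⁻¹)
    first nucleophile + intermediate → target (k = 50.0 L mol⁻¹ s⁻¹)
    intermediate → solvolysis product (k = 0.640 s⁻¹)

For the neighbour with 8.8 mM of second nucleophile, S gives a share of 83.8% at 2.0 min. The computed share in that neighbour is 83.4%.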